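The earlier runs and the new flask are calculated with made-up constants, noise included.

A small charge of D, 25 mM against 1.0 M of Z, turns Z and E into Q, and the readings of Q in this flask rise to 38.8% at 8.00 min and then fall.

| setting | summer | flask |
|---|---|---|
| Z | 1 M | 1.0 M |
| E | 1.3 M | 1.30 M |
| J | 0.50 M | 0.500 M |
| D | 25 mM | 25 mM |
| temperature | 90 °C | 90 °C |
| remark | the very flask that is asked about, followed so far |  |
| time |  | 30 min |

summer run (percent of the Z charged)

| time / min | Q / % | Z / % |
|---|---|---|
| 2.50 | 28.7 | 68.4 |
| 5.00 | 35.8 | 55.3 |
| 8.00 | 38.8 | 46.1 |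
| 10.0 | 38.0 | 41.6 |
| 12.0 | 37.0 | 38.9 |
| 15.0 | 35.3 | 35.2 |
| 20.0 | 33.4 | 30.8 |

(scatter of a reading: 0.3 percentage points)

- Wednesday's: at 30 min raise the temperature by 20 K, then wait 1.0 h
- Monday's: change nothing and wait 1.0 h more
- Friday's: at 30 min add D, 50.0% of the amount charged, then wait 1.0 h
- Saturday's: at 30 min take out 90% of the Q then present, then wait 1.0 h

- what is taken out of Q is counted as made
- the numbers in the tables scatter with a standard deviation of 0.3 percentage points
- on the list of suspects stand: Z + E + D -> D + Q; J + E + D -> D + X; Q + D <-> L + D
- additions bring no volume worth counting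
- the earlier runs do not show what temperature does; that part of a forecast is a guess

* Q, in percent of the Z first charged, at 30 min
* what to do for the largest gain in Q; "none" if nothing gains more than 2 percentage points (Wednesday's / Monday's / Friday's / Saturday's / none)
* Q present, with what was taken out counted in, in percent of the Z first charged, after Friday's
* Q present, with what was taken out counted in, in percent of the Z first charged, after Saturday's

L is read as the charge minus Z minus Q. Let r be L/Q and w the growth of L per unit of Q. For Q ⇌ L, w = kf − kb·r, so w shrinks as r climbs. From 5.00 min to 10.0 min the readings give r = 0.397 and w = 0.0623 min⁻¹. From 12.0 min to 20.0 min they give r = 0.851 and w = 0.0415 min⁻¹. Hence kb = 0.0458 min⁻¹, kf = 0.0805 min⁻¹, and the equilibrium constant K = kf/kb = 1.76. The resting share φ = 1/(1+K) = 36.3% is the part of Q+L that is Q once net exchange stops. The peak is kinetic control, φ thermodynamic control, and the approach takes a time τ = 1/(kf+kb) = 7.92 min.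

If J takes its whole 0.500 M of the 1.30 M of E, the remaining E serves 80.0% of Z. Q+L heads there, and Q heads for 29.0%. At 30 min the reckoning here puts Q near 30.2%.

Monday's: the reckoning here lets Q sink to 29.0%, a loss of 1.2 percentage points.

Friday's: D stands on both sides of each suspect, so the reckoning here shortens τ, keeps φ, and again puts Q near 29.0%.

Wednesday's: the readings show nothing of temperature, so any figure is a guess.

Saturday's: the 90% taken out counts, and the reckoning here lets φ of what remains in the pool return as Q, which gives 46.4%.

The forecast stands a little lower, at 29.8% now, 28.1% after Friday's and 45.4% after Saturday's, and it picks Saturday's, holding that "Extra D only gets there faster".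

The flask gives Q = 29.4% at 30 min, 26.6% after Friday's and 44.2% after Saturday's. The changes are −7.7 points for Wednesday's, −2.8 points for Monday's, −2.8 points for Friday's and 15 points for Saturday's, so the choice is Saturday's.

    Z + E + D → D + Q (k = 0.128 M⁻² s⁻¹, Ea = 70.0 kJ mol⁻¹)
    J + E + D → D + X (k = 0.684 M⁻² s⁻¹, Ea = 48.0 kJ mol⁻¹)
    Q + D ⇌ L + D, rate k3*[D]*[Q] forward; the back reaction follows from the equilibrium constant (K = 2.01, k = 0.0506 M⁻¹ s⁻¹, Ea = 75.0 kJ mol⁻¹, ΔH = 17.0 kJ mol⁻¹)
    (constants at 90 °C)

The passing of Q into L, both ways, is the main reason for what this flask does: in the run without it, Q at 30 min stands at 73.7% rather than 29.4%, and the best choice changes. Put into the Saturday count, the simulated 29.4% and φ give 45.9%, against the 44.2% found. A neighbouring flask with 0.78 M of E keeps 66.5% of its Z, so φ times the Z consumed gives 12.2%, and that flask holds Q at 12.5%.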